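(The readings were generated by integration with constants of no real substance, noise included.)

The ratio of second reagent to substrate, 1.20 equiv, is where your books open: second reagent is charged in more than substrate, and substrate is the limiting reagent, the one whose every mole you follow here.

| setting | cedar | birch | ash | amber | grey | red | violet |
|---|---|---|---|---|---|---|---|
| substrate | 10 mM | 10 mM | 10 mM | 10 mM | 10 mM | 10 mM | 10 mM (fed, over 32.0 h) |
| partner | 2.5 equiv | 2.5 equiv | 2.5 equiv | 2.50 equiv | 2.50 equiv (fed, over 32.0 h) | 2.50 equiv | 2.50 equiv |
| second reagent | 1.2 equiv | 1.2 equiv | 1.2 equiv | 1.20 equiv | 1.20 equiv | 1.20 equiv | 1.20 equiv |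
| third reagent | 3 equiv | 4.2 equiv | 6.6 equiv | 3.00 equiv | 3.00 equiv | 3.00 equiv | 3.00 equiv |
| remark | run made earlier | run made earlier | run made earlier | one stirred flow tank at steady state, fed with the mixture as stated, mean residence time 40 h | a stirred flask in which partner is dosed at a steady rate over 32.0 h without added volume, worked up at 40 h | a closed flask charged with all of it at once and left for 40 h | a stirred flask in which substrate is dosed at a steady rate over 32.0 h without added volume, worked up at 40 h |
| time |  |  |  |  | 40 h | 40 h | 40 h |

| run | time / h | intermediate A / % | product / % |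
|---|---|---|---|
| cedar | 2.00 | 66.1 | 2.1 |
| cedar | 6.00 | 41.6 | 11.9 |
| cedar | 12.0 | 25.8 | 29.0 |
| cedar | 15.0 | 20.7 | 38.0 |
| cedar | 25.0 | 11.6 | 58.9 |
| cedar | 30.0 | 8.2 | 66.5 |
| cedar | 40.0 | 4.7 | 78.6 |
| birch | 4.00 | 52.2 | 7.9 |
| birch | 6.00 | 42.4 | 15.2 |
| birch | 8.00 | 35.4 | 21.3 |
| birch | 15.0 | 20.9 | 47.3 |
| birch | 20.0 | 14.9 | 59.1 |
| birch | 30.0 | 7.8 | 75.4 |
| birch | 50.0 | 3.5 | 90.2 |
| ash | 4.00 | 52.2 | 11.6 |
| ash | 6.00 | 42.1 | 21.8 |
| ash | 8.00 | 33.7 | 30.9 |
| ash | 15.0 | 21.0 | 58.8 |
| ash | 20.0 | 14.6 | 70.8 |
| ash | 30.0 | 9.0 | 84.9 |
| ash | 50.0 | 3.3 | 94.5 |

(standard deviation of a reading: 0.5 percentage points)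

- the stated concentrations are those of everything mixed, before any reaction; amounts are the same in each set-up
- the feed brings no volume worth counting
- the earlier runs were made in a closed, stirred flask

1. the set-up with the highest amount of intermediate A at the outlet or at the end, in percent of the substrate put in ("none" if the first two lie within 2 percentage points) (amber / grey / red / violet / none)
2. amount of intermediate A at the outlet or at the end, in percent of the substrate put in, amber
3. amount of intermediate A at the outlet or at the end, in percent of the substrate put in, grey
4. amount of intermediate A at the outlet or at the end, in percent of the substrate put in, red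
5. amount of intermediate A at the outlet or at the end, in percent of the substrate put in, violet

At 15.0 h the runs read 20.7%, 20.9% and 21.0% of intermediate A, while product climbs from 38.0% to 58.8% as third reagent goes up, so third reagent acts after intermediate A. If each intermediate A lost takes one second reagent with it, the two stay apart by a fixed excess e = 2.00 mM, and ln[(c + e)/c], with c = c(intermediate A), should rise in a straight line. The cedar readings at 6.00 h and 30.0 h give its slope:

k = rise of ln[(c + e)/c] / (e × time between) = 0.0176 mM⁻¹ h⁻¹

This capture constant, the fraction of intermediate A lost per hour and per mM of second reagent, is a reading, and it keeps the ledger. For amber, with residence time τ = 40 h, each litre's substrate is booked like this: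

fed 10 mM = c at the outlet + captured, kτc(c + e) + not yet intermediate A

With the last entry at nothing, the books close at c = 2.43 mM, or 24.3%. That last entry is a small correction. The same line, started from the whole charge at time zero and run forward to 2.00 h in cedar, gives 69.6% against the 66.1% read, a shortfall of 3.5 percentage points. I take that shortfall as my estimate of the last entry in amber too, and an entry held back from the feed moves c at the outlet by its own size scaled by

0.172 = 1/[1 + kτ(2c + e)]

so I take off 0.6 points and commit to 23.7% for amber. For red the line gives 5.12%. The dosed flasks, each with a tail of 8.00 h after its feed, I leave unreckoned and expect between these two.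

The forecast named amber, with 24.4% for amber, 7.3% for grey, 5% for red and 16% for violet, from the finding that “Intermediate A decays identically in all three runs”.

The flasks give 23.1% for amber, 10.2% for grey, 5.42% for red and 16.2% for violet, so amber is highest.

    substrate ⇌ dormant form (K = 1.60, k = 1.20 × 10⁻⁴ s⁻¹)
    second reagent + intermediate A → intermediate B (k = 0.00490 M⁻¹ s⁻¹)
    substrate + partner → intermediate A (k = 0.0450 M⁻¹ s⁻¹)
    third reagent + intermediate B → product (k = 6.60 × 10⁻⁴ M⁻¹ s⁻¹)

Amber stands 0.60 points under my figure. In red, capture of intermediate A by second reagent, taken alone with the other concentrations as charged, has a half-life of 3.3 h, short against the 40 h. Grey is the further case: at 32.0 h it holds 15.5% of intermediate A, with 0.0728% substrate and 0.701% dormant form still to come through. Raising the logarithm by k·e for each hour of the tail gives 9.83%, and adding those two entries in full gives 10.6%, where grey holds 10.2%.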